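**Retrosynthetic overview**

- Feature: the carbocycle C4a–C5–C6–C7–C8–C8a is fused to the 4-pyridone ring at C4a–C8a. C5 (chain) and C8 (OH) are para-related sp3 carbons with cis substituents, and C6 and C7 are plain CH2. This is the pattern left by syn hydrogenation of the benzo ring of a 5,8-disubstituted 4-quinolone.
- Target 15 ⇐ ester 10: the ester carbon is extended (partial reduction, Wittig reaction with 12, alkene hydrogenation) and the silyl ether is cleaved. The phenyl group is brought in only after the arene hydrogenation, which it would not survive.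
- 10 ⇐ quinolone 9: enantioselective hydrogenation of the benzo ring alone sets C5 and C8 together, cis.
- 9 ⇐ aniline 4 + keto ester 5 by Conrad–Limpach synthesis (N1–C2 and C4–C4a), then benzyl-to-silyl exchange; 4 ⇐ 2 + 3 (Negishi coupling); 2 ⇐ 1.
- Ring order: the benzene ring is bought in 1, the pyridone ring is closed in step 4, and the benzene ring is saturated to the carbocycle in step 7.

Key step: step 7

Assumption: which antipode of the carbene ligand leads to (5S,8R) on this substrate class cannot be deduced in advance. The sense of induction is to be established on the first run.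

**Route**

Step 1
Reactants: 1 2-amino-4-bromophenol
Product: 2 2-(benzyloxy)-5-bromoaniline
Conditions: NaH (1.05 equiv), DMF, 0 °C; BnBr (1.0 equiv), 0 °C → rt
Reagents that add atoms: benzyl bromide, BrCc1ccccc1
Why: Williamson ether synthesis, in which the sodium phenoxide is far more nucleophilic than the neutral, electron-poor aniline nitrogen, so one equivalent of benzyl bromide should alkylate oxygen only.

Step 2
Reactants: 2 2-(benzyloxy)-5-bromoaniline; 3 (4-ethoxy-4-oxobutyl)zinc bromide
Product: 4 ethyl 4-[3-amino-4-(benzyloxy)phenyl]butanoate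
Conditions: 3 (1.5 equiv, THF solution), Pd(OAc)2 (2 mol%), SPhos (4 mol%), THF, 50 °C
Reagents that add atoms: none
Why: Negishi sp2–sp3 cross-coupling, in which zerovalent palladium inserts into the unhindered C–Br bond and the primary alkylzinc halide tolerates both the ester and the free NH2, the bulky biaryl phosphine favouring reductive elimination over β-hydride loss.

Step 3
Reactants: 4 ethyl 4-[3-amino-4-(benzyloxy)phenyl]butanoate; 5 methyl 2-methoxy-3-oxobutanoate
Product: 6 methyl (E)-3-{[2-(benzyloxy)-5-(4-ethoxy-4-oxobutyl)phenyl]amino}-2-methoxybut-2-enoate (N–H hydrogen-bonded to the ester carbonyl)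
Conditions: p-TsOH·H2O (5 mol%), cyclohexane, Dean–Stark, reflux
Reagents that add atoms: none
Why: First stage of the Conrad–Limpach synthesis, an acid-catalysed condensation of the aniline with the ketone carbonyl that, at about 80 °C with azeotropic removal of water, should give the β-enamino ester and not the anilide.

Step 4
Reactants: 6 methyl (E)-3-{[2-(benzyloxy)-5-(4-ethoxy-4-oxobutyl)phenyl]amino}-2-methoxybut-2-enoate
Product: 7 ethyl 4-[8-(benzyloxy)-3-methoxy-2-methyl-4-oxo-1,4-dihydroquinolin-5-yl]butanoate
Conditions: Ph2O, 250 °C, 20–30 min (6 added to the hot solvent); cool, dilute with hexane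
Reagents that add atoms: none
Why: Conrad–Limpach thermal cyclisation with loss of methanol, which can close only onto the one free carbon ortho to nitrogen (the other ortho carbon carries the benzyloxy group), so the 5,8-substitution pattern is forced; the aryl benzyl ether and the ethyl ester should survive the short thermolysis.

Step 5
Reactants: 7 ethyl 4-[8-(benzyloxy)-3-methoxy-2-methyl-4-oxo-1,4-dihydroquinolin-5-yl]butanoate
Product: 8 ethyl 4-(8-hydroxy-3-methoxy-2-methyl-4-oxo-1,4-dihydroquinolin-5-yl)butanoate
Conditions: H2 (1 atm), 10% Pd/C, EtOH/THF, rt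
Reagents that add atoms: none
Why: Hydrogenolysis of the benzyl aryl ether over Pd/C at atmospheric pressure, conditions under which the quinolone nucleus and the ester are not reduced; the benzyl group has to go because its phenyl ring would be saturated in step 7.

Step 6
Reactants: 8 ethyl 4-(8-hydroxy-3-methoxy-2-methyl-4-oxo-1,4-dihydroquinolin-5-yl)butanoate
Product: 9 ethyl 4-[8-(tert-butyldimethylsilyloxy)-3-methoxy-2-methyl-4-oxo-1,4-dihydroquinolin-5-yl]butanoate
Conditions: TBSCl (1.2 equiv), imidazole (2.5 equiv), DMF, rt
Reagents that add atoms: tert-butyldimethylsilyl chloride, CC(C)(C)[Si](C)(C)Cl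
Why: Imidazole-promoted silyl ether formation at the phenolic O–H, the vinylogous amide giving no silyl derivative that outlasts aqueous work-up, so that only O8 should carry silicon.

Step 7
Reactants: 9 ethyl 4-[8-(tert-butyldimethylsilyloxy)-3-methoxy-2-methyl-4-oxo-1,4-dihydroquinolin-5-yl]butanoate
Product: 10 ethyl 4-[(5S,8R)-8-(tert-butyldimethylsilyloxy)-3-methoxy-2-methyl-4-oxo-1,4,5,6,7,8-hexahydroquinolin-5-yl]butanoate
Conditions: Ru(2-methylallyl)2(cod) (5 mol%), SINpEt·HBF4 [1,3-bis(1-(naphthalen-1-yl)ethyl)-4,5-dihydroimidazolium tetrafluoroborate] (10 mol%, as the antipode that leads to the 5S,8R product), KOtBu (12 mol%), n-hexane, 70 °C (catalyst preformed); then 9, H2 (100 bar), n-hexane/t-AmOH, 30 °C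
Reagents that add atoms: none
Why: Proposed new method: the preformed ruthenium bis(carbene) complex should bind the π face of the benzo ring of 9, split H2 and pass two molecules of H2 to C5, C6, C7 and C8 from the metal-bound face before the ring is released (C4a=C8a stays as part of the pyridone), so the four new C–H bonds are syn and the C5 chain and the C8 silyloxy group end cis. The closest known reactions are the enantioselective carbocycle hydrogenations of quinolines and related fused arenes with Ru(2-methylallyl)2(cod) and chiral carbene ligands, and the PtO2-in-acid reductions of 4-quinolones to 5,6,7,8-tetrahydro-4-quinolones; their use together on a 5,8-disubstituted 4-quinolone is what is new. No ring is closed and no skeletal bond is formed. The cis relationship of C5 and C8 follows from one-face hydrogen delivery, and the absolute configuration (5S,8R) from the chiral pocket of the two C2-symmetric carbene ligands, which decides which face of the flat quinolone is bound. The step needs ring selectivity and retention of the C8–O bond: the pyridone ring is a fully substituted, electron-rich vinylogous amide that resists reduction, the unsubstituted C6 and C7 leave the benzo ring open to the metal, and the silyl group keeps the half-reduced silyl enol ether from tautomerising to a C8 ketone. The ethyl ester is inert to this catalyst, which is why the chain ends in an ester here and not in a phenyl group.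

Step 8
Reactants: 10 ethyl 4-[(5S,8R)-8-(tert-butyldimethylsilyloxy)-3-methoxy-2-methyl-4-oxo-1,4,5,6,7,8-hexahydroquinolin-5-yl]butanoate
Product: 11 4-[(5S,8R)-8-(tert-butyldimethylsilyloxy)-3-methoxy-2-methyl-4-oxo-1,4,5,6,7,8-hexahydroquinolin-5-yl]butanal
Conditions: iBu2AlH (2.2 equiv), CH2Cl2, −78 °C; MeOH, then aq. KNaC4H4O6 (potassium sodium tartrate), rt
Reagents that add atoms: none
Why: Partial reduction of the ester with iBu2AlH, in which one equivalent is taken up by the acidic pyridone N–H and the second gives a tetrahedral aluminium hemiacetal that is stable at −78 °C and should collapse to the aldehyde only on work-up, the vinylogous amide carbonyl (as its N-aluminate) being too electron-rich to be reduced.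

Step 9
Reactants: 11 4-[(5S,8R)-8-(tert-butyldimethylsilyloxy)-3-methoxy-2-methyl-4-oxo-1,4,5,6,7,8-hexahydroquinolin-5-yl]butanal; 12 benzyltriphenylphosphonium chloride
Product: 13 (5S,8R)-8-(tert-butyldimethylsilyloxy)-3-methoxy-2-methyl-5-(5-phenylpent-4-en-1-yl)-5,6,7,8-tetrahydroquinolin-4(1H)-one (E/Z mixture)
Conditions: 12 (3.0 equiv), NaN(SiMe3)2 (2.9 equiv), THF, 0 °C; then 11, 0 °C → rt
Reagents that add atoms: none
Why: Wittig olefination with the semi-stabilised benzylide, used in excess because the pyridone N–H quenches one equivalent; the alkene geometry is of no consequence since both isomers converge in step 10.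

Step 10
Reactants: 13 (5S,8R)-8-(tert-butyldimethylsilyloxy)-3-methoxy-2-methyl-5-(5-phenylpent-4-en-1-yl)-5,6,7,8-tetrahydroquinolin-4(1H)-one
Product: 14 (5S,8R)-8-(tert-butyldimethylsilyloxy)-3-methoxy-2-methyl-5-(5-phenylpentyl)-5,6,7,8-tetrahydroquinolin-4(1H)-one
Conditions: H2 (1 atm), 10% Pd/C, EtOAc, rt
Reagents that add atoms: none
Why: Heterogeneous hydrogenation of the disubstituted styrenyl alkene, which at atmospheric pressure in a neutral aprotic solvent should leave the phenyl ring, the pyridone, the silyl ether and both stereocentres untouched.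

Step 11
Reactants: 14 (5S,8R)-8-(tert-butyldimethylsilyloxy)-3-methoxy-2-methyl-5-(5-phenylpentyl)-5,6,7,8-tetrahydroquinolin-4(1H)-one
Product: 15 (5S,8R)-8-hydroxy-3-methoxy-2-methyl-5-(5-phenylpentyl)-5,6,7,8-tetrahydroquinolin-4(1H)-one
Conditions: Bu4NF (1.5 equiv), THF, 0 °C → rt
Reagents that add atoms: none
Why: Fluoride-driven desilylation, chosen over acid because acid could ionise the C8–O bond next to the electron-rich pyridone ring and scramble C8, whereas fluoride attacks only silicon and leaves C5 and C8 as set.

**Compound list**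

1 | 2-amino-4-bromophenol | Nc1cc(Br)ccc1O | starting material
2 | 2-(benzyloxy)-5-bromoaniline | Nc1cc(Br)ccc1OCc1ccccc1 | intermediate
3 | (4-ethoxy-4-oxobutyl)zinc bromide | CCOC(=O)CCC[Zn]Br | starting material
4 | ethyl 4-[3-amino-4-(benzyloxy)phenyl]butanoate | CCOC(=O)CCCc1ccc(OCc2ccccc2)c(N)c1 | intermediate
5 | methyl 2-methoxy-3-oxobutanoate | COC(C(C)=O)C(=O)OC | starting material
6 | methyl (E)-3-{[2-(benzyloxy)-5-(4-ethoxy-4-oxobutyl)phenyl]amino}-2-methoxybut-2-enoate | COC(=O)/C(OC)=C(/C)Nc1cc(CCCC(=O)OCC)ccc1OCc1ccccc1 | intermediate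
7 | ethyl 4-[8-(benzyloxy)-3-methoxy-2-methyl-4-oxo-1,4-dihydroquinolin-5-yl]butanoate | CCOC(=O)CCCc1ccc(OCc2ccccc2)c2[nH]c(C)c(OC)c(=O)c12 | intermediate
8 | ethyl 4-(8-hydroxy-3-methoxy-2-methyl-4-oxo-1,4-dihydroquinolin-5-yl)butanoate | CCOC(=O)CCCc1ccc(O)c2[nH]c(C)c(OC)c(=O)c12 | intermediate
9 | ethyl 4-[8-(tert-butyldimethylsilyloxy)-3-methoxy-2-methyl-4-oxo-1,4-dihydroquinolin-5-yl]butanoate | CCOC(=O)CCCc1ccc(O[Si](C)(C)C(C)(C)C)c2[nH]c(C)c(OC)c(=O)c12 | intermediate
10 | ethyl 4-[(5S,8R)-8-(tert-butyldimethylsilyloxy)-3-methoxy-2-methyl-4-oxo-1,4,5,6,7,8-hexahydroquinolin-5-yl]butanoate | COc1c(C)[nH]c2c(c1=O)[C@@H](CCCC(=O)OCC)CC[C@H]2O[Si](C)(C)C(C)(C)C | intermediate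
11 | 4-[(5S,8R)-8-(tert-butyldimethylsilyloxy)-3-methoxy-2-methyl-4-oxo-1,4,5,6,7,8-hexahydroquinolin-5-yl]butanal | COc1c(C)[nH]c2c(c1=O)[C@@H](CCCC=O)CC[C@H]2O[Si](C)(C)C(C)(C)C | intermediate
12 | benzyltriphenylphosphonium chloride | [Cl-].c1ccc(C[P+](c2ccccc2)(c2ccccc2)c2ccccc2)cc1 | starting material
13 | (5S,8R)-8-(tert-butyldimethylsilyloxy)-3-methoxy-2-methyl-5-(5-phenylpent-4-en-1-yl)-5,6,7,8-tetrahydroquinolin-4(1H)-one (E/Z mixture) | COc1c(C)[nH]c2c(c1=O)[C@@H](CCCC=Cc1ccccc1)CC[C@H]2O[Si](C)(C)C(C)(C)C | intermediate
14 | (5S,8R)-8-(tert-butyldimethylsilyloxy)-3-methoxy-2-methyl-5-(5-phenylpentyl)-5,6,7,8-tetrahydroquinolin-4(1H)-one | COc1c(C)[nH]c2c(c1=O)[C@@H](CCCCCc1ccccc1)CC[C@H]2O[Si](C)(C)C(C)(C)C | intermediate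
15 | (5S,8R)-8-hydroxy-3-methoxy-2-methyl-5-(5-phenylpentyl)-5,6,7,8-tetrahydroquinolin-4(1H)-one | COc1c(C)[nH]c2c(c1=O)[C@@H](CCCCCc1ccccc1)CC[C@H]2O | target

**Step count and risks**

Total step count: 11. Longest linear sequence: 11 steps (1 → 15).

Steps most likely to fail:

1. Step 7 (the proposed new method). The catalyst may not turn over on the tetrasubstituted benzo ring, may release the half-reduced silyl enol ether and so erode the cis relationship, may attack the pyridone ring, or may select the face poorly. The fallback uses known chemistry and sets out from 9. Heterogeneous hydrogenation over PtO2 in acetic acid under H2 pressure is the established way to take 4-quinolones to 5,6,7,8-tetrahydro-4-quinolones, with hydrogen delivered from the surface to one face. It should give the racemic cis compound ethyl 4-[(5RS,8SR)-8-(tert-butyldimethylsilyloxy)-3-methoxy-2-methyl-4-oxo-1,4,5,6,7,8-hexahydroquinolin-5-yl]butanoate F1. Resolution of F1 by preparative chromatography on a chiral stationary phase returns to the route at 10.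

2. Step 4. At 250 °C the side-chain ester may degrade, or ring closure next to the three-carbon chain may be slow enough for the enamine to decompose first. The fallback changes the order of bond formation and sets out from 2. Condensation of 2 with 5 (p-TsOH·H2O, cyclohexane, Dean–Stark) should give methyl (E)-3-{[2-(benzyloxy)-5-bromophenyl]amino}-2-methoxybut-2-enoate F2. Thermolysis in Ph2O at 250 °C should give 8-(benzyloxy)-5-bromo-3-methoxy-2-methylquinolin-4(1H)-one F3, with a thermally robust bromine in place of the ester chain. Negishi coupling of F3 with 3 (3 equiv to cover the acidic N–H; Pd(OAc)2, SPhos, THF/NMP, 60 °C) comes back to the route at 7.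

3. Step 8. Over-reduction to the primary alcohol, or incomplete conversion because the pyridone ties up the hydride reagent, may spoil the partial reduction. The fallback is a reduce-then-oxidise sequence and sets out from 10. LiBH4 in THF should reduce the ester fully to (5S,8R)-8-(tert-butyldimethylsilyloxy)-5-(4-hydroxybutyl)-3-methoxy-2-methyl-5,6,7,8-tetrahydroquinolin-4(1H)-one F4. Oxidation of F4 with Dess–Martin periodinane (NaHCO3, CH2Cl2, rt) comes back to the route at 11.

**Further compounds**

F1 | step 7 | ethyl 4-[(5RS,8SR)-8-(tert-butyldimethylsilyloxy)-3-methoxy-2-methyl-4-oxo-1,4,5,6,7,8-hexahydroquinolin-5-yl]butanoate (racemic, cis) | COc1c(C)[nH]c2c(c1=O)[C@@H](CCCC(=O)OCC)CC[C@H]2O[Si](C)(C)C(C)(C)C.COc1c(C)[nH]c2c(c1=O)[C@H](CCCC(=O)OCC)CC[C@@H]2O[Si](C)(C)C(C)(C)C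
F2 | step 4 | methyl (E)-3-{[2-(benzyloxy)-5-bromophenyl]amino}-2-methoxybut-2-enoate | COC(=O)/C(OC)=C(/C)Nc1cc(Br)ccc1OCc1ccccc1
F3 | step 4 | 8-(benzyloxy)-5-bromo-3-methoxy-2-methylquinolin-4(1H)-one | COc1c(C)[nH]c2c(OCc3ccccc3)ccc(Br)c2c1=O
F4 | step 8 | (5S,8R)-8-(tert-butyldimethylsilyloxy)-5-(4-hydroxybutyl)-3-methoxy-2-methyl-5,6,7,8-tetrahydroquinolin-4(1H)-one | COc1c(C)[nH]c2c(c1=O)[C@@H](CCCCO)CC[C@H]2O[Si](C)(C)C(C)(C)C
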